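**Strategy.** The dihydrobenzofuran is disconnected at its C2–C3 bond. The precursor is the complete trans-dibenzylbutyrolactone whose central guaiacyl ring carries an O-(4-benzyloxy-3-methoxybenzyl) ether and, ortho to it, a diazoacetate. A chiral Rh(II) carboxylate turns the diazo carbon (future C3) into a carbene that inserts into one benzylic C–H of the OCH2Ar ether (future C2–H, activated by O1 and the electron-rich aryl); this closes the five-membered O1–C2–C3–C3a–C7a ring, the catalyst sets C2, and base relay then places C3 trans. The lactone stereocentres come from asymmetric hydrogenation and trans-alkylation, the erythro arylglycerol ether from an Evans aldol with Mitsunobu inversion.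

Key step: step 16

Remark: the sense of induction of the two chiral Rh catalysts (steps 3 and 16) is assigned by analogy with simpler substrates and is an assumption; in both cases the antipodal catalyst is equally accessible.
Abbreviations: BV = 4-(benzyloxy)-3-methoxyphenyl; Diox = (4R,5S)-4-BV-2,2-dimethyl-1,3-dioxan-5-yl.

Step 1
Reactants: 1 5-bromovanillin; 2 4-(benzyloxy)-3-methoxybenzyl alcohol
Product: 3 3-bromo-5-methoxy-4-(BV-methoxy)benzaldehyde
Conditions: PPh3, DIAD, THF, 0 °C → rt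
Reagents that add atoms: none
Why: Mitsunobu etherification, in which the acidic, hindered phenol of 1 is alkylated by the oxyphosphonium salt of the primary benzylic alcohol 2; no stereocentre is formed and the aldehyde is inert.

Step 2
Reactants: 3 aryl aldehyde; 4 dimethyl succinate
Product: 5 (E)-4-aryl-3-(methoxycarbonyl)but-3-enoic acid (aryl = 3-bromo-5-methoxy-4-(BV-methoxy)phenyl)
Conditions: NaOMe, MeOH, reflux; then aq. HCl
Reagents that add atoms: none
Why: Stobbe condensation (aldol addition, lactonisation, E1cB opening) should give the (E)-itaconate half ester, and the aryl bromide and benzylic ethers are inert to methoxide.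

Step 3
Reactants: 5 itaconate half ester
Product: 6 (R)-4-aryl-3-(methoxycarbonyl)butanoic acid
Conditions: [Rh(cod)((S,S)-Et-DuPhos)]BF4 (1 mol %), H2 (5 bar), NaOMe (10 mol %), MeOH, rt
Reagents that add atoms: none
Why: Rh–bisphospholane asymmetric hydrogenation of a Stobbe itaconate, bound as its carboxylate, sets the (R)-centre (later lactone C4) by catalyst control, and a homogeneous Rh catalyst should leave ArBr and benzyl ethers alone.

Step 4
Reactants: 6 saturated half ester
Product: 8 (R)-4-[3-bromo-5-methoxy-4-(BV-methoxy)benzyl]dihydrofuran-2(3H)-one, via hydroxy acid 7 (not isolated)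
Conditions: LiBH4, THF, 0 °C → rt; then aq. KHSO4 (pH 3), rt
Reagents that add atoms: none
Why: LiBH4 reduces the ester but not the lithium carboxylate, and mild acidification lactonises the γ-hydroxy acid without touching the stereocentre or the acid-labile benzylic aryl ether.

Step 5
Reactants: 9 methyl vanillate; 10 (R)-4-benzyl-3-(chloroacetyl)oxazolidin-2-one
Product: 11 methyl 4-{2-[(R)-4-benzyl-2-oxooxazolidin-3-yl]-2-oxoethoxy}-3-methoxybenzoate
Conditions: K2CO3, NaI (cat.), acetone, 50 °C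
Reagents that add atoms: none
Why: Williamson-type SN2 displacement of the activated α-chloro imide by the phenoxide, which does not involve the auxiliary stereocentre.

Step 6
Reactants: 11 aryloxyacetyl imide; 12 4-(benzyloxy)-3-methoxybenzaldehyde
Product: 13 syn-aldol adduct (2R,3S)
Conditions: Bu2BOTf, iPr2NEt, CH2Cl2, −78 → 0 °C; then 12, −78 → 0 °C; pH 7 buffer, MeOH, H2O2
Reagents that add atoms: none
Why: Evans boron aldol, in which the Z-boron enolate reacts through a Zimmerman–Traxler chair on the face left open by the (R)-auxiliary, should give the syn (threo) adduct and so fix the aryloxy-bearing carbon (later 8S).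

Step 7
Reactants: 13 syn-aldol adduct
Product: 14 inverted 4-nitrobenzoate (2R,3R)
Conditions: 4-nitrobenzoic acid, PPh3, DIAD, toluene, 0 °C → rt
Reagents that add atoms: 4-nitrobenzoic acid, O=C(O)c1ccc([N+](=O)[O-])cc1
Why: Mitsunobu inversion (SN2 by the carboxylate at the benzylic oxyphosphonium) converts the carbinol centre from S to R, that is threo to erythro, while the α-centre is untouched.

Step 8
Reactants: 14 4-nitrobenzoate
Product: 15 methyl 4-{[(1R,2S)-1-BV-1,3-dihydroxypropan-2-yl]oxy}-3-methoxybenzoate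
Conditions: LiBH4, THF, MeOH (2 equiv), 0 °C
Reagents that add atoms: none
Why: LiBH4 cleaves the N-acyl oxazolidinone reductively to the primary alcohol and reduces the activated nitrobenzoate, whereas the electron-rich methyl benzoate reacts far more slowly at 0 °C.

Step 9
Reactants: 15 erythro 1,3-diol
Product: 16 methyl 4-(Diox-oxy)-3-methoxybenzoate
Conditions: 2,2-dimethoxypropane, PPTS (cat.), acetone, rt
Reagents that add atoms: 2,2-dimethoxypropane, COC(C)(C)OC
Why: acid-catalysed transketalisation gives the six-membered acetonide (trans-diequatorial dioxane), and PPTS is too weak to ionise the benzylic C–O bond.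

Step 10
Reactants: 16 acetonide ester
Product: 17 [4-(Diox-oxy)-3-methoxyphenyl]methanol
Conditions: DIBAL-H, CH2Cl2, −78 → 0 °C; Rochelle salt
Reagents that add atoms: none
Why: DIBAL-H reduction of the aryl ester to the benzylic alcohol, with ketal and ethers stable at low temperature.

Step 11
Reactants: 17 benzylic alcohol
Product: 18 (4R,5S)-4-BV-5-[4-(bromomethyl)-2-methoxyphenoxy]-2,2-dimethyl-1,3-dioxane
Conditions: CBr4, PPh3, 2,6-lutidine, CH2Cl2, 0 °C (used crude)
Reagents that add atoms: carbon tetrabromide, BrC(Br)(Br)Br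
Why: Appel reaction (bromide SN2 on the alkoxyphosphonium) under buffered, non-acidic conditions that should spare the acetonide.

Step 12
Reactants: 19 bromoacetyl bromide; 20 2-(trimethylsilyl)ethanol
Product: 21 2-(trimethylsilyl)ethyl bromoacetate
Conditions: pyridine, CH2Cl2, 0 °C → rt
Reagents that add atoms: none
Why: O-acylation by the acid bromide is much faster than SN2 at the CH2Br group.

Step 13
Reactants: 8 β-benzyl lactone; 18 benzylic bromide
Product: 22 (3R,4R)-4-[3-bromo-5-methoxy-4-(BV-methoxy)benzyl]-3-[3-methoxy-4-(Diox-oxy)benzyl]dihydrofuran-2(3H)-one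
Conditions: LiHMDS, THF, −78 °C; then 18, DMPU, −78 → −40 °C
Reagents that add atoms: none
Why: alkylation of the lactone lithium enolate anti to the C4 benzyl group (substrate control) should give the 3,4-trans lactone, the standard entry to dibenzylbutyrolactone lignans, and the amide base does not exchange the aryl bromide.

Step 14
Reactants: 22 aryl bromide; 21 2-(trimethylsilyl)ethyl bromoacetate
Product: 24 2-(trimethylsilyl)ethyl arylacetate (Br of 22 replaced by CH2CO2CH2CH2SiMe3), via zinc reagent 23 (not isolated)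
Conditions: 21, Zn dust (TMSCl-activated), THF, rt; then 22, Pd(dba)2 (5 mol %), Q-Phos (5 mol %), THF, 60 °C
Reagents that add atoms: none
Why: Pd-catalysed α-arylation with a Reformatsky zinc enolate (Negishi-type coupling), which does not add to the lactone and tolerates the benzylic ethers and the ketal.

Step 15
Reactants: 24 arylacetate
Product: 25 2-(trimethylsilyl)ethyl aryl(diazo)acetate
Conditions: p-ABSA, DBU, MeCN, 0 °C → rt
Reagents that add atoms: 4-acetamidobenzenesulfonyl azide, CC(=O)Nc1ccc(cc1)S(=O)(=O)N=[N+]=[N-]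
Why: Regitz diazo transfer to the benzylic arylacetate CH2, which DBU deprotonates in preference to the less acidic lactone α-CH.

Step 16
Reactants: 25 aryl diazoacetate
Product: 27 trans-(2S,3S)-2-BV-2,3-dihydrobenzofuran-3-carboxylate, via cis ester 26 (not isolated)
Conditions: Rh2(R-PTTL)4 (2 mol %), toluene, −60 → −20 °C (slow addition of 25); then DBU, 40 °C
Reagents that add atoms: none
Why: Rh2(R-PTTL)4 converts the donor/acceptor diazoester into a Rh carbene at the future C3, which inserts through a concerted, hydride-transfer-like three-centre transition state into one of the two benzylic C–H bonds of the ortho OCH2Ar ether and so forms the C2–C3 bond. The closest known reaction is the Rh(II)-catalysed intramolecular C–H insertion of 2-(benzyloxy)aryl diazoacetates to cis-2-aryl-2,3-dihydrobenzofuran-3-carboxylates. The single ring is closed by 1,5-C–H insertion, a five-membered closure through C–C bond formation between the carbene carbon and the oxygen-bound benzylic carbon. C2 is set by the chiral catalyst, which selects one of the two hydrogens (reagent control, the remote lactone and dioxane centres being spectators); C3 first forms cis in the compact insertion transition state and is then equilibrated by DBU through the ester enolate to the more stable 2,3-trans arrangement, so C2 relays its configuration to C3. The step needs site selectivity for this C–H bond over all other benzylic and ether C–H bonds and over carbene dimerisation, secured by its 1,5-relationship to the carbene, its activation by O1 and the 4-alkoxy-3-methoxyphenyl group, the impossibility of a four-membered oxonium ylide, and low temperature with slow addition. Ring opening by β-elimination during epimerisation is disfavoured because the C2–O1 bond lies in the ring plane, orthogonal to the enolate π-system.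

Step 17
Reactants: 27 trans silylethyl ester
Product: 28 trans-(2S,3S)-2,3-dihydrobenzofuran-3-carboxylic acid
Conditions: TBAF, THF, 0 °C → rt; aq. NH4Cl
Reagents that add atoms: none
Why: fluoride-induced fragmentation of the 2-silylethyl ester frees the acid without hydroxide, so the lactone is never opened, and C3 already sits in its stable trans arrangement.

Step 18
Reactants: 28 carboxylic acid
Product: 30 di-O-benzyl triol (benzofuran CH2OH and free 1,3-diol), via acetonide alcohol 29 (not isolated)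
Conditions: BH3·THF, THF, 0 °C → rt; then AcOH/H2O (4:1), 45 °C
Reagents that add atoms: none
Why: borane reduces a carboxylic acid through its acyloxyborane far faster than a γ-lactone, and aqueous acetic acid then hydrolyses the acetonide without ionising the benzylic C–O bonds.

Step 19
Reactants: 30 di-O-benzyl triol
Product: 31 target CNP0298853.1
Conditions: H2 (1 atm), 10 % Pd/C, EtOAc/MeOH, rt
Reagents that add atoms: none
Why: hydrogenolysis of the two aryl benzyl ethers under neutral conditions should be much faster than cleavage of the benzylic C7–OH and ring C2–O1 bonds, and no stereocentre is touched.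

**Compound list**

1 | 5-bromovanillin (3-bromo-4-hydroxy-5-methoxybenzaldehyde) | COc1cc(C=O)cc(Br)c1O | starting material
2 | 4-(benzyloxy)-3-methoxybenzyl alcohol | COc1cc(CO)ccc1OCc1ccccc1 | starting material
3 | 3-bromo-5-methoxy-4-[(4-benzyloxy-3-methoxyphenyl)methoxy]benzaldehyde | COc1cc(C=O)cc(Br)c1OCc1ccc(OCc2ccccc2)c(OC)c1 | intermediate
4 | dimethyl succinate | COC(=O)CCC(=O)OC | starting material
5 | (E)-4-{3-bromo-5-methoxy-4-[(4-benzyloxy-3-methoxyphenyl)methoxy]phenyl}-3-(methoxycarbonyl)but-3-enoic acid | COC(=O)/C(CC(=O)O)=C/c1cc(OC)c(OCc2ccc(OCc3ccccc3)c(OC)c2)c(Br)c1 | intermediate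
6 | (R)-4-{3-bromo-5-methoxy-4-[(4-benzyloxy-3-methoxyphenyl)methoxy]phenyl}-3-(methoxycarbonyl)butanoic acid | COC(=O)[C@@H](CC(=O)O)Cc1cc(OC)c(OCc2ccc(OCc3ccccc3)c(OC)c2)c(Br)c1 | intermediate
7 | (R)-4-{3-bromo-5-methoxy-4-[(4-benzyloxy-3-methoxyphenyl)methoxy]phenyl}-3-(hydroxymethyl)butanoic acid | OC[C@@H](CC(=O)O)Cc1cc(OC)c(OCc2ccc(OCc3ccccc3)c(OC)c2)c(Br)c1 | intermediate
8 | (R)-4-{3-bromo-5-methoxy-4-[(4-benzyloxy-3-methoxyphenyl)methoxy]benzyl}dihydrofuran-2(3H)-one | O=C1C[C@@H](Cc2cc(OC)c(OCc3ccc(OCc4ccccc4)c(OC)c3)c(Br)c2)CO1 | intermediate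
9 | methyl vanillate (methyl 4-hydroxy-3-methoxybenzoate) | COC(=O)c1ccc(O)c(OC)c1 | starting material
10 | (R)-4-benzyl-3-(chloroacetyl)oxazolidin-2-one | O=C(CCl)N1[C@H](Cc2ccccc2)COC1=O | starting material
11 | methyl 4-{2-[(R)-4-benzyl-2-oxooxazolidin-3-yl]-2-oxoethoxy}-3-methoxybenzoate | COC(=O)c1ccc(OCC(=O)N2[C@H](Cc3ccccc3)COC2=O)c(OC)c1 | intermediate
12 | 4-(benzyloxy)-3-methoxybenzaldehyde | COc1cc(C=O)ccc1OCc1ccccc1 | starting material
13 | methyl 4-{[(2R,3S)-1-[(R)-4-benzyl-2-oxooxazolidin-3-yl]-3-(4-benzyloxy-3-methoxyphenyl)-3-hydroxy-1-oxopropan-2-yl]oxy}-3-methoxybenzoate (syn) | COc1cc([C@H](O)[C@@H](Oc2ccc(C(=O)OC)cc2OC)C(=O)N2[C@H](Cc3ccccc3)COC2=O)ccc1OCc1ccccc1 | intermediate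
14 | methyl 4-{[(2R,3R)-1-[(R)-4-benzyl-2-oxooxazolidin-3-yl]-3-(4-benzyloxy-3-methoxyphenyl)-3-(4-nitrobenzoyloxy)-1-oxopropan-2-yl]oxy}-3-methoxybenzoate | COc1cc([C@@H](OC(=O)c2ccc([N+](=O)[O-])cc2)[C@@H](Oc2ccc(C(=O)OC)cc2OC)C(=O)N2[C@H](Cc3ccccc3)COC2=O)ccc1OCc1ccccc1 | intermediate
15 | methyl 4-{[(1R,2S)-1-(4-benzyloxy-3-methoxyphenyl)-1,3-dihydroxypropan-2-yl]oxy}-3-methoxybenzoate (erythro) | COc1cc([C@@H](O)[C@H](CO)Oc2ccc(C(=O)OC)cc2OC)ccc1OCc1ccccc1 | intermediate
16 | methyl 4-{[(4R,5S)-4-(4-benzyloxy-3-methoxyphenyl)-2,2-dimethyl-1,3-dioxan-5-yl]oxy}-3-methoxybenzoate | COc1cc([C@H]2OC(C)(C)OC[C@@H]2Oc2ccc(C(=O)OC)cc2OC)ccc1OCc1ccccc1 | intermediate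
17 | (4-{[(4R,5S)-4-(4-benzyloxy-3-methoxyphenyl)-2,2-dimethyl-1,3-dioxan-5-yl]oxy}-3-methoxyphenyl)methanol | COc1cc([C@H]2OC(C)(C)OC[C@@H]2Oc2ccc(CO)cc2OC)ccc1OCc1ccccc1 | intermediate
18 | (4R,5S)-4-(4-benzyloxy-3-methoxyphenyl)-5-[4-(bromomethyl)-2-methoxyphenoxy]-2,2-dimethyl-1,3-dioxane | COc1cc([C@H]2OC(C)(C)OC[C@@H]2Oc2ccc(CBr)cc2OC)ccc1OCc1ccccc1 | intermediate
19 | bromoacetyl bromide | BrCC(Br)=O | starting material
20 | 2-(trimethylsilyl)ethanol | C[Si](C)(C)CCO | starting material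
21 | 2-(trimethylsilyl)ethyl bromoacetate | C[Si](C)(C)CCOC(=O)CBr | intermediate
22 | (3R,4R)-4-[3-bromo-5-methoxy-4-(BV-methoxy)benzyl]-3-[3-methoxy-4-(Diox-oxy)benzyl]dihydrofuran-2(3H)-one | COc1cc([C@H]2OC(C)(C)OC[C@@H]2Oc2ccc(C[C@H]3C(=O)OC[C@@H]3Cc3cc(OC)c(OCc4ccc(OCc5ccccc5)c(OC)c4)c(Br)c3)cc2OC)ccc1OCc1ccccc1 | intermediate
23 | [2-oxo-2-(2-trimethylsilylethoxy)ethyl]zinc bromide | C[Si](C)(C)CCOC(=O)C[Zn]Br | intermediate
24 | 2-(trimethylsilyl)ethyl 2-{3-methoxy-2-(BV-methoxy)-5-[((3R,4R)-4-[3-methoxy-4-(Diox-oxy)benzyl]-5-oxotetrahydrofuran-3-yl)methyl]phenyl}acetate | COc1cc([C@H]2OC(C)(C)OC[C@@H]2Oc2ccc(C[C@H]3C(=O)OC[C@@H]3Cc3cc(OC)c(OCc4ccc(OCc5ccccc5)c(OC)c4)c(CC(=O)OCC[Si](C)(C)C)c3)cc2OC)ccc1OCc1ccccc1 | intermediate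
25 | 2-(trimethylsilyl)ethyl 2-diazo-2-{3-methoxy-2-(BV-methoxy)-5-[((3R,4R)-4-[3-methoxy-4-(Diox-oxy)benzyl]-5-oxotetrahydrofuran-3-yl)methyl]phenyl}acetate | COc1cc([C@H]2OC(C)(C)OC[C@@H]2Oc2ccc(C[C@H]3C(=O)OC[C@@H]3Cc3cc(OC)c(OCc4ccc(OCc5ccccc5)c(OC)c4)c(C(=[N+]=[N-])C(=O)OCC[Si](C)(C)C)c3)cc2OC)ccc1OCc1ccccc1 | intermediate
26 | 2-(trimethylsilyl)ethyl (2S,3R)-2-BV-7-methoxy-5-{[(3R,4R)-4-[3-methoxy-4-(Diox-oxy)benzyl]-5-oxotetrahydrofuran-3-yl]methyl}-2,3-dihydro-1-benzofuran-3-carboxylate (cis) | COc1cc([C@H]2OC(C)(C)OC[C@@H]2Oc2ccc(C[C@H]3C(=O)OC[C@@H]3Cc3cc(OC)c4c(c3)[C@@H](C(=O)OCC[Si](C)(C)C)[C@@H](c3ccc(OCc5ccccc5)c(OC)c3)O4)cc2OC)ccc1OCc1ccccc1 | intermediate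
27 | 2-(trimethylsilyl)ethyl (2S,3S)-2-BV-7-methoxy-5-{[(3R,4R)-4-[3-methoxy-4-(Diox-oxy)benzyl]-5-oxotetrahydrofuran-3-yl]methyl}-2,3-dihydro-1-benzofuran-3-carboxylate (trans) | COc1cc([C@H]2OC(C)(C)OC[C@@H]2Oc2ccc(C[C@H]3C(=O)OC[C@@H]3Cc3cc(OC)c4c(c3)[C@H](C(=O)OCC[Si](C)(C)C)[C@@H](c3ccc(OCc5ccccc5)c(OC)c3)O4)cc2OC)ccc1OCc1ccccc1 | intermediate
28 | (2S,3S)-2-BV-7-methoxy-5-{[(3R,4R)-4-[3-methoxy-4-(Diox-oxy)benzyl]-5-oxotetrahydrofuran-3-yl]methyl}-2,3-dihydro-1-benzofuran-3-carboxylic acid | COc1cc([C@H]2OC(C)(C)OC[C@@H]2Oc2ccc(C[C@H]3C(=O)OC[C@@H]3Cc3cc(OC)c4c(c3)[C@H](C(=O)O)[C@@H](c3ccc(OCc5ccccc5)c(OC)c3)O4)cc2OC)ccc1OCc1ccccc1 | intermediate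
29 | (3R,4R)-4-{[(2S,3R)-2-BV-3-(hydroxymethyl)-7-methoxy-2,3-dihydro-1-benzofuran-5-yl]methyl}-3-[3-methoxy-4-(Diox-oxy)benzyl]dihydrofuran-2(3H)-one | COc1cc([C@H]2OC(C)(C)OC[C@@H]2Oc2ccc(C[C@H]3C(=O)OC[C@@H]3Cc3cc(OC)c4c(c3)[C@H](CO)[C@@H](c3ccc(OCc5ccccc5)c(OC)c3)O4)cc2OC)ccc1OCc1ccccc1 | intermediate
30 | (3R,4R)-4-{[(2S,3R)-2-BV-3-(hydroxymethyl)-7-methoxy-2,3-dihydro-1-benzofuran-5-yl]methyl}-3-(4-{[(1R,2S)-1-BV-1,3-dihydroxypropan-2-yl]oxy}-3-methoxybenzyl)dihydrofuran-2(3H)-one | COc1cc([C@@H](O)[C@H](CO)Oc2ccc(C[C@H]3C(=O)OC[C@@H]3Cc3cc(OC)c4c(c3)[C@H](CO)[C@@H](c3ccc(OCc5ccccc5)c(OC)c3)O4)cc2OC)ccc1OCc1ccccc1 | intermediate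
31 | CNP0298853.1: (3R,4R)-3-(4-{[(1R,2S)-1,3-dihydroxy-1-(4-hydroxy-3-methoxyphenyl)propan-2-yl]oxy}-3-methoxybenzyl)-4-{[(2S,3R)-2-(4-hydroxy-3-methoxyphenyl)-3-(hydroxymethyl)-7-methoxy-2,3-dihydro-1-benzofuran-5-yl]methyl}dihydrofuran-2(3H)-one | COc1cc([C@@H](O)[C@H](CO)Oc2ccc(C[C@H]3C(=O)OC[C@@H]3Cc3cc(OC)c4c(c3)[C@H](CO)[C@@H](c3ccc(O)c(OC)c3)O4)cc2OC)ccc1O | target

**Step count.** Total: 19 steps. Longest linear sequence: 14 steps (steps 5–11, then 13–19).

**Steps most likely to fail**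

Step 16. The catalyst may discriminate the two benzylic hydrogens incompletely on this 7-methoxy pattern, because the flanking methoxy group twists the OCH2Ar group out of plane. That would leave a remote diastereomer that is hard to remove. Carbene dimerisation and loss of material during the base epimerisation are further risks. The fallback closes the same ring through O1–C2 instead of C2–C3 and uses auxiliary control instead of catalyst control. It sets out from arylacetate 24. TBAF in THF frees the arylacetic acid F1. Pivaloyl chloride and Et3N, then (S)-4-benzyloxazolidin-2-one and LiCl, give the N-arylacetyl oxazolidinone F2. Bu2BOTf/iPr2NEt and aldehyde 12 give the syn-aldol adduct F3, in which the auxiliary sets the future C3. NaBH4 in THF/H2O at 0 °C removes the auxiliary reductively, should leave the γ-lactone untouched, and gives the 1,3-diol F4. BF3·OEt2 in CH2Cl2 at −78 °C with 1,3-dimethoxybenzene ionises the 4-alkoxybenzylic carbinol. The ring-bound ether oxygen captures the cation in a five-membered closure and gives up its 4-benzyloxy-3-methoxybenzyl group to the scavenger, and the C3 substituent directs the aryl group trans. The product is acetonide alcohol 29, where the route is rejoined (aqueous acetic acid of step 18, then step 19).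

Step 7. The oxyphosphonium intermediate may eliminate by E1cB across the acidic α-C–H of the imide, or the electron-rich benzylic centre may ionise and give partial retention. The fallback makes the erythro relationship directly in an anti-aldol instead of by inversion. It sets out from methyl vanillate 9. Alkylation with (S)-4-benzyl-3-(chloroacetyl)oxazolidin-2-one (K2CO3, NaI, acetone) gives the enantiomeric-auxiliary imide F5. The magnesium halide-catalysed direct anti-aldol (MgCl2 10 mol %, Et3N, TMSCl, EtOAc, rt) with aldehyde 12 should give, through the chelated Z-enolate, the O-silylated anti adduct F6. TFA in MeOH removes the silyl group to give the anti-aldol adduct F7 (2R,3R). LiBH4 as in step 8 then gives diol 15, where the route is rejoined.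

Step 14. Oxidative addition at the hindered, electron-rich aryl bromide may be slow, so that protodebromination or protonation of the zinc enolate takes over. The fallback reverses the polarity, with an aryl nucleophile and an α-halo ester electrophile. It sets out from bromide 22. Miyaura borylation (B2pin2, Pd(dppf)Cl2, KOAc, dioxane, 80 °C) gives the aryl pinacol boronate F8. Suzuki-type coupling of F8 with bromoacetate 21 (Pd(OAc)2, P(o-tol)3, anhydrous K3PO4, THF, rt) gives arylacetate 24, where the route is rejoined.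

Further compounds
F1 | step 16 | 2-{3-methoxy-2-(BV-methoxy)-5-[((3R,4R)-4-[3-methoxy-4-(Diox-oxy)benzyl]-5-oxotetrahydrofuran-3-yl)methyl]phenyl}acetic acid | COc1cc([C@H]2OC(C)(C)OC[C@@H]2Oc2ccc(C[C@H]3C(=O)OC[C@@H]3Cc3cc(OC)c(OCc4ccc(OCc5ccccc5)c(OC)c4)c(CC(=O)O)c3)cc2OC)ccc1OCc1ccccc1
F2 | step 16 | (S)-4-benzyl-3-(arylacetyl)oxazolidin-2-one of acid F1 | COc1cc([C@H]2OC(C)(C)OC[C@@H]2Oc2ccc(C[C@H]3C(=O)OC[C@@H]3Cc3cc(OC)c(OCc4ccc(OCc5ccccc5)c(OC)c4)c(CC(=O)N4[C@@H](Cc5ccccc5)COC4=O)c3)cc2OC)ccc1OCc1ccccc1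
F3 | step 16 | (2S,3S)-syn-aldol adduct of F2 with aldehyde 12 (3-hydroxy-3-BV-2-aryl-propanoyl imide) | COc1cc([C@H]2OC(C)(C)OC[C@@H]2Oc2ccc(C[C@H]3C(=O)OC[C@@H]3Cc3cc(OC)c(OCc4ccc(OCc5ccccc5)c(OC)c4)c([C@H](C(=O)N4[C@@H](Cc5ccccc5)COC4=O)[C@H](O)c4ccc(OCc5ccccc5)c(OC)c4)c3)cc2OC)ccc1OCc1ccccc1
F4 | step 16 | (1S,2R)-1-BV-2-aryl-propane-1,3-diol (aryl = the lactone-bearing 3-methoxy-2-(BV-methoxy)phenyl ring) | COc1cc([C@H]2OC(C)(C)OC[C@@H]2Oc2ccc(C[C@H]3C(=O)OC[C@@H]3Cc3cc(OC)c(OCc4ccc(OCc5ccccc5)c(OC)c4)c([C@H](CO)[C@H](O)c4ccc(OCc5ccccc5)c(OC)c4)c3)cc2OC)ccc1OCc1ccccc1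
F5 | step 7 | methyl 4-{2-[(S)-4-benzyl-2-oxooxazolidin-3-yl]-2-oxoethoxy}-3-methoxybenzoate | COC(=O)c1ccc(OCC(=O)N2[C@@H](Cc3ccccc3)COC2=O)c(OC)c1
F6 | step 7 | O-trimethylsilyl (2R,3R)-anti-aldol adduct on the (S)-auxiliary | COc1cc([C@@H](O[Si](C)(C)C)[C@@H](Oc2ccc(C(=O)OC)cc2OC)C(=O)N2[C@@H](Cc3ccccc3)COC2=O)ccc1OCc1ccccc1
F7 | step 7 | (2R,3R)-anti-aldol adduct on the (S)-auxiliary | COc1cc([C@@H](O)[C@@H](Oc2ccc(C(=O)OC)cc2OC)C(=O)N2[C@@H](Cc3ccccc3)COC2=O)ccc1OCc1ccccc1
F8 | step 14 | aryl pinacol boronate (Br of 22 replaced by Bpin) | COc1cc([C@H]2OC(C)(C)OC[C@@H]2Oc2ccc(C[C@H]3C(=O)OC[C@@H]3Cc3cc(OC)c(OCc4ccc(OCc5ccccc5)c(OC)c4)c(B4OC(C)(C)C(C)(C)O4)c3)cc2OC)ccc1OCc1ccccc1
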